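**Plan**
The retrosynthesis cuts two bonds on ring B together: the ether bond O–C1' and the adjacent C2'–Br bond. Ring B carries only this oxygen and this bromine, on neighbouring carbons, so it corresponds to unsubstituted benzyne taking up an oxygen nucleophile and a bromine electrophile.
This leaves ring A as the fully substituted 3,5,6-tribromo-2-methoxyphenol. Its OH is traced back to a formyl group, its OMe to a phenolic OH, and Br-3 and Br-5 to electrophilic bromination.
In the forward direction no ring is built. Ring A is bought as 2-bromo-6-hydroxybenzaldehyde and elaborated in three steps (dibromination, O-methylation, formyl-to-hydroxyl oxidation).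
The two rings are joined in the last step, which also places the fourth bromine.
The target has no stereocentre, so only regiochemistry has to be controlled. On ring A it follows from three directing groups that agree, and on ring B from the symmetry of benzyne.

Key step: step 4

Assumption: 2-bromo-6-hydroxybenzaldehyde, 2-(trimethylsilyl)phenyl triflate and carbon tetrabromide are taken as catalogue chemicals.

**Step 1**
Reactants: 1 2-bromo-6-hydroxybenzaldehyde
Product: 3 3,5,6-tribromo-2-hydroxybenzaldehyde, via 5,6-dibromosalicylaldehyde 2 (not isolated)
Conditions: Br2 (2.2 equiv), NaOAc (2.5 equiv), AcOH, rt to 50 °C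
Reagents that add atoms: bromine, BrBr
Why: Electrophilic aromatic bromination, modelled on the classical dibromination of salicylaldehyde: the hydroxyl group (ortho/para), the formyl group (meta) and the C6 bromine (ortho/para) all direct to C3 and C5, so these two carbons are filled and C4, meta to OH, stays free.

**Step 2**
Reactants: 3 3,5,6-tribromo-2-hydroxybenzaldehyde
Product: 4 3,5,6-tribromo-2-methoxybenzaldehyde
Conditions: MeI (1.5 equiv), K2CO3 (1.5 equiv), DMF, rt
Reagents that add atoms: iodomethane, CI
Why: Williamson ether synthesis: the strongly acidic phenol is fully ionised by K2CO3 and the small electrophile MeI reaches the oxygen between CHO and Br, as in the routine O-methylation of 3,5-dibromosalicylaldehyde, while the aldehyde and the C–Br bonds are inert.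

**Step 3**
Reactants: 4 3,5,6-tribromo-2-methoxybenzaldehyde
Product: 6 3,5,6-tribromo-2-methoxyphenol, via aryl formate 5 (not isolated)
Conditions: mCPBA (2 equiv), CH2Cl2, 40 °C; evaporate; MeOH, cat. HCl, rt
Reagents that add atoms: 3-chloroperoxybenzoic acid, OOC(=O)c1cccc(Cl)c1
Why: Baeyer–Villiger oxidation of an ortho-alkoxybenzaldehyde: in the Criegee adduct the aryl group, assisted by the ortho-methoxy lone pair and by relief of crowding at the di-ortho-flanked carbonyl, should migrate in preference to hydride, and the activated aryl formate 5 is then cleaved by acid-catalysed transesterification to methanol without touching the ether or the C–Br bonds.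

**Step 4**
Reactants: 6 3,5,6-tribromo-2-methoxyphenol; 7 2-(trimethylsilyl)phenyl trifluoromethanesulfonate; 8 carbon tetrabromide
Product: 12 1,2,5-tribromo-3-(2-bromophenoxy)-4-methoxybenzene, via potassium phenolate 9 (not isolated), via benzyne 10 (not isolated), via aryl anion 11 (not isolated)
Conditions: KH (1.0 equiv), dry THF, 0 °C; then 8 (3 equiv), KF (4 equiv), 18-crown-6 (4 equiv), 7 (2 equiv, slow addition), 0 °C to rt
Reagents that add atoms: 2-(trimethylsilyl)phenyl trifluoromethanesulfonate 7 (the C6H4 unit), C[Si](C)(C)c1ccccc1OS(=O)(=O)C(F)(F)F; carbon tetrabromide 8 (the bromine), BrC(Br)(Br)Br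
Why: Proposed new method: fluoride attacks the silicon of 7 and triflate departs to release benzyne 10, the oxygen of phenolate 9 adds to the strained triple bond (O–C1'), and the 2-aryloxyphenyl anion 11 so formed attacks a bromine atom of 8 in a halophilic substitution (C2'–Br) that expels tribromomethanide. The closest known reaction types are the fluoride-triggered three-component aryne couplings in which an amine or sulfur nucleophile adds and the aryl anion takes halogen from a polyhalomethane or a perfluoroaryl halide, and the two-component O-arylation of phenols by the same aryne precursor; new here is the pairing of an aryloxide with bromine transfer. No ring closes and no stereocentre arises, and because benzyne is symmetric the two new bonds can end up on neighbouring carbons in only one way. The selectivity needed is bromine capture by 11 ahead of protonation and ahead of bromine exchange with the C–Br bonds of ring A; the first is secured by THF in place of acetonitrile and by removal of the only O–H as H2, the second by an excess of 8, whose departing carbanion is far better stabilised than any aryl anion. Bromination of 9 itself by 8 should be slow because the sole free carbon, C4, lies between two bromines on an electron-poor ring, and slow addition of 7 keeps benzyne scarce so that tribromomethanide and bromide intercept little of it. The absence of any transition metal leaves all four C–Br bonds untouched, and the high electrophilicity of benzyne compensates for the weak, di-ortho-flanked nucleophile.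

**Compound list**
1 | 2-bromo-6-hydroxybenzaldehyde | O=Cc1c(O)cccc1Br | starting material
2 | 5,6-dibromo-2-hydroxybenzaldehyde | O=Cc1c(O)ccc(Br)c1Br | intermediate
3 | 3,5,6-tribromo-2-hydroxybenzaldehyde | O=Cc1c(O)c(Br)cc(Br)c1Br | intermediate
4 | 3,5,6-tribromo-2-methoxybenzaldehyde | COc1c(Br)cc(Br)c(Br)c1C=O | intermediate
5 | 3,5,6-tribromo-2-methoxyphenyl formate | COc1c(Br)cc(Br)c(Br)c1OC=O | intermediate
6 | 3,5,6-tribromo-2-methoxyphenol | COc1c(Br)cc(Br)c(Br)c1O | intermediate
7 | 2-(trimethylsilyl)phenyl trifluoromethanesulfonate | C[Si](C)(C)c1ccccc1OS(=O)(=O)C(F)(F)F | starting material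
8 | carbon tetrabromide | BrC(Br)(Br)Br | starting material
9 | potassium 3,5,6-tribromo-2-methoxyphenolate | COc1c(Br)cc(Br)c(Br)c1[O-].[K+] | intermediate
10 | benzyne (1,2-didehydrobenzene) | C1=CC#CC=C1 | intermediate
11 | [2-(3,5,6-tribromo-2-methoxyphenoxy)phenyl]potassium | COc1c(Br)cc(Br)c(Br)c1Oc1cccc[c-]1.[K+] | intermediate
12 | 1,2,5-tribromo-3-(2-bromophenoxy)-4-methoxybenzene | COc1c(Br)cc(Br)c(Br)c1Oc1ccccc1Br | target

**Total step count:** 4
**Longest linear sequence:** 4 steps (1 to 12)

**Steps most likely to fail**

Step 4 (Proposed new method).
- The aryl anion may pick up a proton faster than a bromine.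
- Benzyne may be consumed by tribromomethanide or bromide.
- The hindered, electron-poor phenolate may add too slowly.

The fallback sets out from 6 and comes back at 12. It delivers ring B with its bromine already in place. Commercial 1-bromo-2-iodobenzene is oxidised with mCPBA and TsOH·H2O in MeCN and treated in the same pot with 1,3,5-trimethoxybenzene. This gives (2-bromophenyl)(2,4,6-trimethoxyphenyl)iodonium 4-methylbenzenesulfonate F1. Phenol 6 is then O-arylated with F1 (KOtBu, THF, 40 °C) by ligand coupling at trivalent iodine. This is a known metal-free diaryl ether synthesis that tolerates di-ortho-substituted and halogenated phenols. The electron-rich trimethoxyphenyl group stays on iodine, so only the 2-bromophenyl group is transferred.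

Step 3.
- Hydride may migrate instead of aryl in the Criegee adduct, which amounts to over-oxidation of the aldehyde.
- The peracid may add only slowly to the shielded carbonyl.

The fallback sets out from 4 and comes back at 6. It replaces the oxygen insertion by a nitrogen insertion. Pinnick oxidation (NaClO2, NaH2PO4, 2-methyl-2-butene, t-BuOH/H2O) gives 3,5,6-tribromo-2-methoxybenzoic acid F2. The Schmidt reaction (NaN3, conc. H2SO4, CHCl3, 45 °C) runs through the acylium ion and is at its best with di-ortho-substituted benzoic acids. It gives 3,5,6-tribromo-2-methoxyaniline F3. Diazotisation (NaNO2, H2SO4/AcOH, 0 °C) leads to 3,5,6-tribromo-2-methoxybenzenediazonium hydrogen sulfate F4. Hydroxy-dediazoniation with Cu2O and Cu(NO3)2 in water at rt then furnishes 6.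

Step 1.
- Bromine may attack ipso at the formyl-bearing carbon of the free phenol, with loss of the formyl group.
- The reaction may stall after the first bromination.

The fallback sets out from 1 and comes back at 4, so it replaces steps 1 and 2. The phenol is capped first (MeI, K2CO3, DMF) to give 2-bromo-6-methoxybenzaldehyde F5. This is dibrominated with NBS (2.2 equiv) in conc. H2SO4 at rt, by way of 5,6-dibromo-2-methoxybenzaldehyde F6. The methyl ether cannot form the dienone that leads to deformylation. Protonated NBS is strong enough for the deactivated ring. OMe, CHO and Br still direct to the same two carbons.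

**Further compounds**
F1 | step 4 | (2-bromophenyl)(2,4,6-trimethoxyphenyl)iodonium 4-methylbenzenesulfonate | COc1cc(OC)c([I+]c2ccccc2Br)c(OC)c1.Cc1ccc(cc1)S(=O)(=O)[O-]
F2 | step 3 | 3,5,6-tribromo-2-methoxybenzoic acid | COc1c(Br)cc(Br)c(Br)c1C(=O)O
F3 | step 3 | 3,5,6-tribromo-2-methoxyaniline | COc1c(Br)cc(Br)c(Br)c1N
F4 | step 3 | 3,5,6-tribromo-2-methoxybenzenediazonium hydrogen sulfate | COc1c(Br)cc(Br)c(Br)c1[N+]#N.OS(=O)(=O)[O-]
F5 | step 1 | 2-bromo-6-methoxybenzaldehyde | COc1cccc(Br)c1C=O
F6 | step 1 | 5,6-dibromo-2-methoxybenzaldehyde | COc1ccc(Br)c(Br)c1C=O
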